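Remark: the lower unit carries flavan numbering (O1, C2–C8a, rings A, B, C); the chain is Cα (CH2 on the phloroglucinol ring), Cβ (carbinol), Cγ (diarylmethine on C8); Bn = benzyl, TBS = tert-butyldimethylsilyl, MOM = methoxymethyl; lactol 27 is assumed usable as its mixture of C2 anomers because C2 becomes trigonal again in step 18.

## Analysis of the target

The target 38 is a 2,3-cis-flavan-3-ol 3-O-gallate whose C8 carries an open three-carbon chain: Cγ is bonded to C8 and to a second pyrogallol ring, Cβ carries the second gallate, and Cα is bonded to a 2,4,6-trihydroxyphenyl ring. There are four stereocentres in two isolated pairs, C2(R)/C3(R) on ring C with aryl and ester cis, and Cβ(R)/Cγ(S) in the chain; no induction can pass between the pairs, so each needs its own reagent control. Drawn with Cα–Cβ–Cγ–C8 as a zigzag, the Cβ oxygen and the Cγ pyrogallol ring are anti, which corresponds to a syn addition of ring A and oxygen across an (E)-cinnamoyl unit. The molecule holds seventeen phenolic hydroxyl groups (four pyrogallol triads that oxidise in air), two aryl esters, a benzylic aryl ether (O1–C2) and a doubly benzylic C–H (Cγ) that open or epimerise once the phenols are free. The difficulty is threefold: regiocontrol on ring A (C8 against C6, C8a–O against C5–O), the 2,3-cis relationship that equilibration does not provide, and a diarylmethine between two electron-rich rings that no ionising reaction can set reliably. The strategy rests on ring C: C3 is an oxygen-bearing carbon joined to the benzylic C4, which sits on C4a next to the C8a oxygen, so C4=C4a–C8a=O is an ortho-quinone methide heterodiene and C2–C3 is an α-oxygenated aldehyde.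

## Retrosynthetic reasoning

**Protecting groups and esters (38 ⇒ 37 ⇒ 34 + 36).** All seventeen phenols are carried as benzyl ethers and freed in the last step, so no free pyrogallol or phloroglucinol unit meets base, acid or oxidant. The two gallate esters are cut next. In diol 34 the only free hydroxyl groups are C3–OH and Cβ–OH, so one operation with two equivalents of chloride 36 (from two equivalents of acid 35) installs both esters.

**O1–C2 (34 ⇒ 33 ⇒ 32).** Ring C is opened at the benzylic ether bond. The forward reaction is an intramolecular Mitsunobu etherification of the C8a phenol onto the C2 carbinol of 32. It inverts C2, so the anti (1S,2R) alcohol 32 gives the 2,3-cis flavan 33, from which 34 follows by desilylation. The cis isomer is thus fixed by a stereospecific closure and not by equilibration.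

**C2–ring B (32 ⇒ 27 + 31).** Lactol 27 reacts as a masked aldehyde with a free C8a phenol. Addition of Grignard reagent 31 forms the C2–aryl bond and reopens O1–C2 in one step. Working at the aldehyde oxidation level is preferred to a detour through the carboxylic oxidation level, because a later anti-selective carbonyl reduction next to a bulky silyl ether cannot be relied on, whereas non-chelated Felkin–Anh addition to 27 gives the anti alcohol 32 as the inherent outcome.

**C3–C4 and O1–C2, the key disconnection (27 ⇒ 24 + 25).** Both bonds are cut together. C2 and C3 leave as aldehyde 25, and ring A remains as ortho-quinone methide 26, released from sulfone 24. The cut is made here because the heterodiene 26 and the enamine of 25 form exactly these two bonds in one operation. C3 is then the α-carbon of an enamine, where a chiral secondary amine controls the face. C5–O is benzylated, so only the C8a oxygen can enter the heterodiene, and the 8-linkage follows by construction. The forward reaction has to set C3 (R) next to a bulky, electron-rich C8 substituent.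

**C4a–CH2 (24 ⇒ 23 ⇒ 22 ⇒ 21 ⇒ 20).** The sulfonylmethyl group of 24 is traced to benzylic alcohol 23 and then to aldehyde 22, introduced by magnesium-phenoxide-directed ortho-formylation of phenol 21. That reaction touches only the ring with the free phenol and only its ortho position, so the other trialkoxyphenyl ring and C6 stay untouched. The phenol 21 is unmasked from MOM ether 20.

**Cα–aryl (20 ⇒ 19 ⇒ 15 + 18).** Silyl ether 20 comes from alcohol 19. The phloroglucinol ring is attached last to the chain by opening terminal epoxide 15 at its CH2 with Grignard reagent 18 (from bromide 17, from 16). Cβ is not touched, and the most nucleophilic arene enters only after the enolate and hydride steps.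

**Cβ–O and the auxiliary (15 ⇒ 13 ⇒ 12 ⇒ 10).** Epoxide 15 comes from diol 13 by activation of the primary hydroxyl as tosylate 14, so Cβ is retained. Diol 13 comes from reductive removal of the oxazolidinone from 12. The Cβ oxygen comes from hydroxylation of the auxiliary-bound enolate 11 of imide 10.

**Cγ–C8 (10 ⇒ 5 + 9).** Ring A is added as arylmagnesium reagent 9 (from MOM ether 7 of phenol 6 through aryllithium 8) to cinnamoyl imide 5 (from aldehyde 1 through acid 2, mixed anhydride 4 and auxiliary 3). Conjugate addition and hydroxylation are steered by the same auxiliary from the same face. That is a syn addition of ring A and oxygen across the (E)-alkene, which is the Cβ/Cγ relationship of 38. No benzylic cation or quinone methide is involved at Cγ.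

**Ring B nucleophile (31 ⇒ 30 ⇒ 29 ⇒ 28).** Bromide 30, the source of 31, comes from 28 by demethylation to triol 29 and benzylation.

## Alternatives that were turned down

**Alternative 1:** The Cβ–O bond would be made last from a Cα=Cβ alkene on a finished 8-substituted flavan. A dimethylsilyl hydride on the C7 oxygen would add across the (E)-alkene under Pt2[(CH2=CHSiMe2)2O]3 (zerovalent platinum) to give cyclic silyl ether A1 (Si on Cβ, H on Cα), and Tamao–Fleming oxidation would convert Cβ–Si into Cβ–OH with retention.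
- For: the tether enforces the six-membered mode, Cβ is relayed from Cγ inside a ring, and no Cβ protecting group is carried.
- Against: C7–OH must be distinguished from C5–OH; the alkene is a trialkoxystyrene whose electronic bias puts silicon on Cα, against the tether; the peroxide oxidation meets a freed electron-rich phenol; and the plan presupposes both the 8-substituted cis-flavan and the Cγ stereocentre.
- Comparison: for Cβ alone it is as short as the hydroxylation/epoxide sequence here and needs no auxiliary, which is a real advantage. The chosen route offers instead a Cβ/Cγ pair fixed by one auxiliary of known sense and a ring C construction that needs no preformed flavan.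

**Alternative 2:** Ring A itself would be disconnected (C4a–C8a and C5–C6, with C8–C8a broken and re-formed). A four-carbon cyclobutenone component carrying the chain and an oxygenated two-carbon alkyne component carrying C4–C3–C2 would be heated, passing through a vinylketene, a (2+2) adduct and a 6π closure to phenol A2 with only C8a–OH free.
- For: the mechanism dictates all six ring A positions and delivers the three oxygens already differentiated. The chosen route must secure this by directed metalation and ortho-specific formylation, so the alternative is stronger on this point and on convergence.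
- Against: each partner is a long synthesis, and the alkyne partner must already hold C2 and C3, so both stereochemical problems are moved and not solved. The annulation runs hot with nine benzyl ethers and four different silyl or tert-butyl ethers. Cγ sits next to a carbon that becomes part of the ketene π-system, so its C–H becomes acidic. Ring C still has to be closed by the same Mitsunobu step.
- Comparison: the chosen route builds ring C catalytically onto a cheap, existing ring A in fewer operations and under mild conditions.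

**Alternative 3:** Cα–Cβ and Cγ–aryl would be formed in one step. A boron ate complex, made from the benzylic pinacol boronate of the phloroglucinol unit and a (Z)-alkenyllithium on C8 of the finished flavan, would meet the pyrogallol aryl triflate under Pd(OAc)2 and the chiral ferrocenyl bisphosphine MandyPhos. The benzyl group migrates from boron to Cβ while the aryl–palladium is delivered to Cγ, giving boronate A3, whose C–B bond is then oxidised to C–OH.
- For: three fragments are joined and both chain stereocentres are set in a single catalytic step with defined anti addition. On the Cβ/Cγ pair this is clearly shorter than the auxiliary sequence used here.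
- Against: the alkene is β-substituted by a 2,6-dioxygenated aryl group, the migrating group is a hindered benzyl, the triflate is electron-rich and slow in oxidative addition, the alkenyllithium must be generated beside several benzyl ethers, and the catalyst must override two existing stereocentres. It also presupposes the 8-functionalised cis-flavan.
- Comparison: the ceiling in step economy is higher and the predictability lower. The chosen strategy spends more steps on the chain but uses reactions of known stereochemical sense and keeps its one untested combination on the construction of ring C.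

Key step: step 15

## Route

Step 1
Reactants: 1 3,4,5-tris(benzyloxy)benzaldehyde
Product: 2 (2E)-3-[3,4,5-tris(benzyloxy)phenyl]prop-2-enoic acid
Conditions: malonic acid, pyridine, piperidine (cat.), 90 °C
Reagents that add atoms: malonic acid, OC(=O)CC(=O)O
Why: Knoevenagel–Doebner condensation; decarboxylation of the arylidene malonic acid under equilibrating conditions should give the (E)-acid only.

Step 2
Reactants: 2 (2E)-3-[3,4,5-tris(benzyloxy)phenyl]prop-2-enoic acid; 3 (4S)-4-benzyl-1,3-oxazolidin-2-one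
Product: 5 (4S)-4-benzyl-3-{(2E)-3-[3,4,5-tris(benzyloxy)phenyl]prop-2-enoyl}-1,3-oxazolidin-2-one, via mixed pivalic anhydride 4 (not isolated)
Conditions: t-BuCOCl, Et3N, THF, −20 °C; then 3, LiCl, −20 °C → rt
Reagents that add atoms: none
Why: N-acylation of the oxazolidinone through the mixed anhydride; the hindered pivaloyl carbonyl directs attack to the cinnamoyl carbonyl, and LiCl with Et3N makes the auxiliary nucleophilic enough without a strong base.

Step 3
Reactants: 6 3,5-bis(benzyloxy)phenol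
Product: 7 1,3-bis(benzyloxy)-5-(methoxymethoxy)benzene
Conditions: MeOCH2Cl, i-Pr2NEt, CH2Cl2, 0 °C → rt
Reagents that add atoms: chloromethyl methyl ether, COCCl
Why: O-alkylation of the phenol (Williamson-type acetal formation); the MOM ether marks the oxygen that becomes O1 and is the directing group for the metalation in step 4.

Step 4
Reactants: 7 1,3-bis(benzyloxy)-5-(methoxymethoxy)benzene; 5 cinnamoyl imide
Product: 10 (4S)-4-benzyl-3-{(3S)-3-[2,4-bis(benzyloxy)-6-(methoxymethoxy)phenyl]-3-[3,4,5-tris(benzyloxy)phenyl]propanoyl}-1,3-oxazolidin-2-one, via aryllithium 8 (not isolated), via arylmagnesium bromide 9 (not isolated)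
Conditions: 7, n-BuLi, TMEDA, Et2O, 0 °C; MgBr2·OEt2, −78 → 0 °C; CuBr·SMe2 (30 mol %), THF/Me2S, −20 °C; then 5, −20 → 0 °C; aq NH4Cl
Reagents that add atoms: none
Why: Directed ortho-metalation at the carbon flanked by OMOM and OBn (the chelating acetal is the stronger director), transmetalation to magnesium, and copper-catalysed conjugate addition to the metal-chelated s-cis N-enoyl oxazolidinone; the aryl group should add to the β-face opposite the C4 benzyl group, which sets Cγ as S.

Step 5
Reactants: 10 conjugate adduct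
Product: 12 (4S)-4-benzyl-3-{(2S,3S)-3-[2,4-bis(benzyloxy)-6-(methoxymethoxy)phenyl]-2-hydroxy-3-[3,4,5-tris(benzyloxy)phenyl]propanoyl}-1,3-oxazolidin-2-one, via sodium enolate 11 (not isolated)
Conditions: NaN(SiMe3)2, THF, −78 °C; 3-phenyl-2-(phenylsulfonyl)oxaziridine, −78 °C; AcOH
Reagents that add atoms: 3-phenyl-2-(phenylsulfonyl)oxaziridine, O=S(=O)(c1ccccc1)N1OC1c1ccccc1
Why: Auxiliary-controlled hydroxylation of the chelated (Z)-sodium enolate with the Davis oxaziridine; oxygen is transferred to the face opposite the C4 benzyl group, the same face that received ring A in step 4, so aryl and oxygen are syn across the former (E)-alkene and Cβ is set as required.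

Step 6
Reactants: 12 α-hydroxy imide
Product: 13 (2S,3S)-3-[2,4-bis(benzyloxy)-6-(methoxymethoxy)phenyl]-3-[3,4,5-tris(benzyloxy)phenyl]propane-1,2-diol
Conditions: LiBH4, MeOH (1 equiv), THF, 0 °C
Reagents that add atoms: none
Why: Reductive cleavage of the N-acyl oxazolidinone at the exocyclic carbonyl; neither stereocentre is enolisable under these conditions and auxiliary 3 is recovered.

Step 7
Reactants: 13 diol
Product: 15 (2S)-2-{(S)-[2,4-bis(benzyloxy)-6-(methoxymethoxy)phenyl][3,4,5-tris(benzyloxy)phenyl]methyl}oxirane, via primary tosylate 14 (not isolated)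
Conditions: NaH, 1-(p-toluenesulfonyl)imidazole, THF, 0 °C → rt
Reagents that add atoms: none
Why: Selective sulfonylation of the primary alkoxide followed by intramolecular Williamson closure (3-exo-tet) by the secondary alkoxide; the Cβ–O bond is not broken, so Cβ is retained.

Step 8
Reactants: 16 1,3,5-tris(benzyloxy)benzene
Product: 17 2-bromo-1,3,5-tris(benzyloxy)benzene
Conditions: NBS, CH2Cl2, 0 °C
Reagents that add atoms: N-bromosuccinimide, O=C1CCC(=O)N1Br
Why: Electrophilic aromatic bromination; the three free positions are equivalent and the first bromine deactivates the ring, so one monobromide should form.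

Step 9
Reactants: 17 2-bromo-1,3,5-tris(benzyloxy)benzene; 15 epoxide
Product: 19 (1S,2R)-1-[2,4-bis(benzyloxy)-6-(methoxymethoxy)phenyl]-1-[3,4,5-tris(benzyloxy)phenyl]-3-[2,4,6-tris(benzyloxy)phenyl]propan-2-ol, via arylmagnesium bromide 18 (not isolated)
Conditions: 17, Mg, THF, 50 °C; then CuI (10 mol %), 15, THF, −30 → 0 °C; aq NH4Cl
Reagents that add atoms: none
Why: Copper-catalysed SN2 opening of the terminal epoxide at its CH2 by the aryl Grignard reagent forms Cα–aryl; Cβ is untouched, and its descriptor changes from S to R only because the new CH2Ar group ranks below Cγ.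

Step 10
Reactants: 19 secondary alcohol
Product: 20 tert-butyldimethylsilyl ether of 19 at Cβ, (1S,2R)
Conditions: t-BuMe2SiOTf, 2,6-lutidine, CH2Cl2, −78 → 0 °C
Reagents that add atoms: tert-butyldimethylsilyl trifluoromethanesulfonate, CC(C)(C)[Si](C)(C)OS(=O)(=O)C(F)(F)F
Why: Silylation of a hindered secondary alcohol with the silyl triflate; the Cβ oxygen must be masked for the Grignard and Mitsunobu steps and freed later without touching benzyl ethers.

Step 11
Reactants: 20 MOM ether
Product: 21 3,5-bis(benzyloxy)-2-{(1S,2R)-2-(tert-butyldimethylsilyloxy)-1-[3,4,5-tris(benzyloxy)phenyl]-3-[2,4,6-tris(benzyloxy)phenyl]propyl}phenol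
Conditions: ZnBr2, n-PrSH, CH2Cl2, 0 °C
Reagents that add atoms: none
Why: Lewis-acid-mediated acetal exchange removes the aryl MOM group; the thiol captures the methoxymethyl cation so that it cannot alkylate the trialkoxyphenyl rings, and the hindered secondary silyl ether and the benzyl ethers should persist.

Step 12
Reactants: 21 phenol
Product: 22 4,6-bis(benzyloxy)-2-hydroxy-3-{(1S,2R)-2-(tert-butyldimethylsilyloxy)-1-[3,4,5-tris(benzyloxy)phenyl]-3-[2,4,6-tris(benzyloxy)phenyl]propyl}benzaldehyde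
Conditions: MgCl2, Et3N, (CH2O)n, THF, 65 °C
Reagents that add atoms: formaldehyde (as paraformaldehyde), C=O
Why: Casnati–Skattebøl ortho-formylation; formaldehyde is delivered within the magnesium phenoxide, so only the ring with the free phenol reacts and only at its one free ortho carbon (C4a), not at C6 or on the other trialkoxyphenyl ring.

Step 13
Reactants: 22 salicylaldehyde
Product: 23 3,5-bis(benzyloxy)-2-(hydroxymethyl)-6-{(1S,2R)-2-(tert-butyldimethylsilyloxy)-1-[3,4,5-tris(benzyloxy)phenyl]-3-[2,4,6-tris(benzyloxy)phenyl]propyl}phenol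
Conditions: NaBH4, THF/MeOH, 0 °C
Reagents that add atoms: none
Why: Hydride reduction of the aldehyde; the electron-rich ortho-hydroxybenzyl alcohol is kept cold and used directly.

Step 14
Reactants: 23 ortho-hydroxybenzyl alcohol
Product: 24 3,5-bis(benzyloxy)-2-[(4-methylbenzenesulfonyl)methyl]-6-{(1S,2R)-2-(tert-butyldimethylsilyloxy)-1-[3,4,5-tris(benzyloxy)phenyl]-3-[2,4,6-tris(benzyloxy)phenyl]propyl}phenol
Conditions: p-TolSO2H, CH2Cl2, 0 °C → rt
Reagents that add atoms: p-toluenesulfinic acid, Cc1ccc(cc1)S(=O)O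
Why: Acid-promoted benzylic substitution: the sulfinic acid ionises the very electron-rich benzylic alcohol and the sulfinate is alkylated at sulfur, giving the bench-stable sulfone as a latent ortho-quinone methide.

Step 15
Reactants: 24 2-(tosylmethyl)phenol; 25 (tert-butyldimethylsilyloxy)acetaldehyde
Product: 27 (3R)-5,7-bis(benzyloxy)-3-(tert-butyldimethylsilyloxy)-8-{(1S,2R)-2-(tert-butyldimethylsilyloxy)-1-[3,4,5-tris(benzyloxy)phenyl]-3-[2,4,6-tris(benzyloxy)phenyl]propyl}-3,4-dihydro-2H-chromen-2-ol (C2 anomers), via ortho-quinone methide 26 (not isolated)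
Conditions: 25 (2 equiv), (S)-α,α-diphenylprolinol trimethylsilyl ether (20 mol %), Na2CO3, CH2Cl2, 0 °C → rt
Reagents that add atoms: none
Why: Base removes the phenolic proton of 24 and p-toluenesulfinate leaves, giving ortho-quinone methide 26 (C8a=O, C4a=CH2), while 25 condenses with the amine to the (E)-enamine. The enamine α-carbon adds to the exocyclic methylene in a Michael-type step that forms C3–C4 and rearomatises ring A, and the phenoxide then closes onto the iminium carbon (6-exo-trig) to form O1–C2; hydrolysis of the N,O-acetal releases lactol 27 and the catalyst. The closest known reaction type is the secondary-amine-catalysed (4+2) annulation of aldehydes with ortho-quinone methides generated in situ from 2-(sulfonylmethyl)phenols. C3 is the only stereocentre fixed here: the diphenyl(silyloxy)methyl group shields one face of the s-trans enamine, and attack on the open face with the (S)-catalyst corresponds to 3R. The step needs regiocontrol of the heterodiene, which is secured because C8a–OH is the only free phenol and C5–O is benzylated. It also needs chemoselectivity for the enamine over the trialkoxyphenyl rings, which the far higher nucleophilicity of the enamine and the unhindered methylene should provide. C2 forms as both anomers, which is of no consequence.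

Step 16
Reactants: 28 5-bromo-1,2,3-trimethoxybenzene
Product: 29 5-bromobenzene-1,2,3-triol
Conditions: BBr3, CH2Cl2, −78 °C → rt; H2O
Reagents that add atoms: none
Why: Lewis-acid cleavage of the three aryl methyl ethers; the aryl bromide is inert, and the air-sensitive triol is benzylated at once.

Step 17
Reactants: 29 5-bromobenzene-1,2,3-triol
Product: 30 5-bromo-1,2,3-tris(benzyloxy)benzene
Conditions: BnBr, K2CO3, DMF, 60 °C
Reagents that add atoms: benzyl bromide, BrCc1ccccc1
Why: Williamson etherification of the three phenols.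

Step 18
Reactants: 30 5-bromo-1,2,3-tris(benzyloxy)benzene; 27 lactol
Product: 32 (1S,2R)-3-{4,6-bis(benzyloxy)-2-hydroxy-3-[(1S,2R)-2-(tert-butyldimethylsilyloxy)-1-[3,4,5-tris(benzyloxy)phenyl]-3-[2,4,6-tris(benzyloxy)phenyl]propyl]phenyl}-2-(tert-butyldimethylsilyloxy)-1-[3,4,5-tris(benzyloxy)phenyl]propan-1-ol, via arylmagnesium bromide 31 (not isolated)
Conditions: 30, Mg, THF, 50 °C; then 27, THF, −78 → 0 °C; aq NH4Cl
Reagents that add atoms: none
Why: Grignard addition to a lactol: one equivalent of the reagent deprotonates the lactol, whose magnesium salt opens to the α-silyloxy aldehyde; a second equivalent adds under Felkin–Anh control with the bulky, non-chelating silyloxy group anti to the incoming aryl group, which should give the anti (1S,2R) alcohol.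

Step 19
Reactants: 32 anti alcohol with free C8a phenol
Product: 33 (2R,3R)-5,7-bis(benzyloxy)-3-(tert-butyldimethylsilyloxy)-8-{(1S,2R)-2-(tert-butyldimethylsilyloxy)-1-[3,4,5-tris(benzyloxy)phenyl]-3-[2,4,6-tris(benzyloxy)phenyl]propyl}-2-[3,4,5-tris(benzyloxy)phenyl]-3,4-dihydro-2H-chromene
Conditions: PPh3, i-PrO2CN=NCO2i-Pr, THF, 0 °C → rt
Reagents that add atoms: none
Why: Intramolecular Mitsunobu etherification (6-exo-tet): the phenol displaces the benzylic oxyphosphonium with inversion, turning C2 (S) of the anti alcohol into C2 (R) and giving the 2,3-cis flavan; the β-silyloxy group and the two meta-alkoxy groups of ring B disfavour ionisation.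

Step 20
Reactants: 33 bis-silyl ether
Product: 34 (2R,3R)-5,7-bis(benzyloxy)-8-{(1S,2R)-2-hydroxy-1-[3,4,5-tris(benzyloxy)phenyl]-3-[2,4,6-tris(benzyloxy)phenyl]propyl}-2-[3,4,5-tris(benzyloxy)phenyl]-3,4-dihydro-2H-chromen-3-ol
Conditions: HF·pyridine, THF, 0 °C → rt
Reagents that add atoms: none
Why: Fluoride-driven cleavage of both secondary silyl ethers; with every phenol benzylated there is no quinone methide pathway for epimerisation at C2 or Cγ.

Step 21
Reactants: 34 diol; 35 3,4,5-tris(benzyloxy)benzoic acid (two equivalents are built into the product, about 2.5 equiv are used)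
Product: 37 perbenzylated bis-gallate (C3 and Cβ 3,4,5-tris(benzyloxy)benzoates of 34), via acid chloride 36 (not isolated)
Conditions: 35 (2.5 equiv), (COCl)2, DMF (cat.), CH2Cl2, rt, then evaporation; 34, DMAP, Et3N, CH2Cl2, rt → 40 °C
Reagents that add atoms: 3,4,5-tris(benzyloxy)benzoic acid (second equivalent of 35), OC(=O)c1cc(OCc9ccccc9)c(OCc9ccccc9)c(OCc9ccccc9)c1
Why: DMAP-catalysed esterification of both secondary alcohols by acid chloride 36 through the acylpyridinium ion, each hydroxyl taking up one galloyl unit so that two equivalents of 35 end up in 37; the acid chloride is chosen because the axial C3–OH and the Cβ–OH next to the diarylmethine are both hindered.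

Step 22
Reactants: 37 perbenzylated bis-gallate
Product: 38 target, (2R,3R)-5,7-dihydroxy-8-[(1S,2R)-2-(3,4,5-trihydroxybenzoyloxy)-1-(3,4,5-trihydroxyphenyl)-3-(2,4,6-trihydroxyphenyl)propyl]-2-(3,4,5-trihydroxyphenyl)-3,4-dihydro-2H-chromen-3-yl 3,4,5-trihydroxybenzoate
Conditions: H2 (1 atm), Pd(OH)2/C, THF/MeOH, rt
Reagents that add atoms: none
Why: Hydrogenolysis of the seventeen benzyl ethers; the aryl esters, the ring C ether and the diarylmethine should survive at ambient pressure, and the product is handled under inert gas.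

## Compound list

1 | 3,4,5-tris(benzyloxy)benzaldehyde | O=Cc1cc(OCc9ccccc9)c(OCc9ccccc9)c(OCc9ccccc9)c1 | starting material
2 | (2E)-3-[3,4,5-tris(benzyloxy)phenyl]prop-2-enoic acid | OC(=O)/C=C/c1cc(OCc9ccccc9)c(OCc9ccccc9)c(OCc9ccccc9)c1 | intermediate
3 | (4S)-4-benzyl-1,3-oxazolidin-2-one | O=C1OC[C@H](Cc2ccccc2)N1 | starting material
4 | (2E)-3-[3,4,5-tris(benzyloxy)phenyl]prop-2-enoic pivalic anhydride | CC(C)(C)C(=O)OC(=O)/C=C/c1cc(OCc9ccccc9)c(OCc9ccccc9)c(OCc9ccccc9)c1 | intermediate (not isolated)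
5 | (4S)-4-benzyl-3-{(2E)-3-[3,4,5-tris(benzyloxy)phenyl]prop-2-enoyl}-1,3-oxazolidin-2-one | O=C1OC[C@H](Cc2ccccc2)N1C(=O)/C=C/c1cc(OCc9ccccc9)c(OCc9ccccc9)c(OCc9ccccc9)c1 | intermediate
6 | 3,5-bis(benzyloxy)phenol | Oc1cc(OCc9ccccc9)cc(OCc9ccccc9)c1 | starting material
7 | 1,3-bis(benzyloxy)-5-(methoxymethoxy)benzene | COCOc1cc(OCc9ccccc9)cc(OCc9ccccc9)c1 | intermediate
8 | [2,4-bis(benzyloxy)-6-(methoxymethoxy)phenyl]lithium | [Li]c1c(OCOC)cc(OCc9ccccc9)cc1OCc9ccccc9 | intermediate (not isolated)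
9 | [2,4-bis(benzyloxy)-6-(methoxymethoxy)phenyl]magnesium bromide | Br[Mg]c1c(OCOC)cc(OCc9ccccc9)cc1OCc9ccccc9 | intermediate (not isolated)
10 | (4S)-4-benzyl-3-{(3S)-3-[2,4-bis(benzyloxy)-6-(methoxymethoxy)phenyl]-3-[3,4,5-tris(benzyloxy)phenyl]propanoyl}-1,3-oxazolidin-2-one | O=C1OC[C@H](Cc2ccccc2)N1C(=O)C[C@@H](c1cc(OCc9ccccc9)c(OCc9ccccc9)c(OCc9ccccc9)c1)c1c(OCc9ccccc9)cc(OCc9ccccc9)cc1OCOC | intermediate
11 | sodium (Z)-enolate of 10 | [Na]O/C(=C\[C@@H](c1cc(OCc9ccccc9)c(OCc9ccccc9)c(OCc9ccccc9)c1)c1c(OCc9ccccc9)cc(OCc9ccccc9)cc1OCOC)N1C(=O)OC[C@@H]1Cc1ccccc1 | intermediate (not isolated)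
12 | (4S)-4-benzyl-3-{(2S,3S)-3-[2,4-bis(benzyloxy)-6-(methoxymethoxy)phenyl]-2-hydroxy-3-[3,4,5-tris(benzyloxy)phenyl]propanoyl}-1,3-oxazolidin-2-one | O=C1OC[C@H](Cc2ccccc2)N1C(=O)[C@@H](O)[C@@H](c1cc(OCc9ccccc9)c(OCc9ccccc9)c(OCc9ccccc9)c1)c1c(OCc9ccccc9)cc(OCc9ccccc9)cc1OCOC | intermediate
13 | (2S,3S)-3-[2,4-bis(benzyloxy)-6-(methoxymethoxy)phenyl]-3-[3,4,5-tris(benzyloxy)phenyl]propane-1,2-diol | OC[C@@H](O)[C@@H](c1cc(OCc9ccccc9)c(OCc9ccccc9)c(OCc9ccccc9)c1)c1c(OCc9ccccc9)cc(OCc9ccccc9)cc1OCOC | intermediate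
14 | (2S,3S)-3-[2,4-bis(benzyloxy)-6-(methoxymethoxy)phenyl]-2-hydroxy-3-[3,4,5-tris(benzyloxy)phenyl]propyl 4-methylbenzenesulfonate | Cc1ccc(cc1)S(=O)(=O)OC[C@@H](O)[C@@H](c1cc(OCc9ccccc9)c(OCc9ccccc9)c(OCc9ccccc9)c1)c1c(OCc9ccccc9)cc(OCc9ccccc9)cc1OCOC | intermediate (not isolated)
15 | (2S)-2-{(S)-[2,4-bis(benzyloxy)-6-(methoxymethoxy)phenyl][3,4,5-tris(benzyloxy)phenyl]methyl}oxirane | C1O[C@H]1[C@@H](c1cc(OCc9ccccc9)c(OCc9ccccc9)c(OCc9ccccc9)c1)c1c(OCc9ccccc9)cc(OCc9ccccc9)cc1OCOC | intermediate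
16 | 1,3,5-tris(benzyloxy)benzene | c1c(OCc9ccccc9)cc(OCc9ccccc9)cc1OCc9ccccc9 | starting material
17 | 2-bromo-1,3,5-tris(benzyloxy)benzene | Brc1c(OCc9ccccc9)cc(OCc9ccccc9)cc1OCc9ccccc9 | intermediate
18 | [2,4,6-tris(benzyloxy)phenyl]magnesium bromide | Br[Mg]c1c(OCc9ccccc9)cc(OCc9ccccc9)cc1OCc9ccccc9 | intermediate (not isolated)
19 | (1S,2R)-1-[2,4-bis(benzyloxy)-6-(methoxymethoxy)phenyl]-1-[3,4,5-tris(benzyloxy)phenyl]-3-[2,4,6-tris(benzyloxy)phenyl]propan-2-ol | O[C@H](Cc1c(OCc9ccccc9)cc(OCc9ccccc9)cc1OCc9ccccc9)[C@@H](c1cc(OCc9ccccc9)c(OCc9ccccc9)c(OCc9ccccc9)c1)c1c(OCc9ccccc9)cc(OCc9ccccc9)cc1OCOC | intermediate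
20 | tert-butyl{[(1S,2R)-1-[2,4-bis(benzyloxy)-6-(methoxymethoxy)phenyl]-1-[3,4,5-tris(benzyloxy)phenyl]-3-[2,4,6-tris(benzyloxy)phenyl]propan-2-yl]oxy}dimethylsilane | CC(C)(C)[Si](C)(C)O[C@H](Cc1c(OCc9ccccc9)cc(OCc9ccccc9)cc1OCc9ccccc9)[C@@H](c1cc(OCc9ccccc9)c(OCc9ccccc9)c(OCc9ccccc9)c1)c1c(OCc9ccccc9)cc(OCc9ccccc9)cc1OCOC | intermediate
21 | 3,5-bis(benzyloxy)-2-{(1S,2R)-2-(tert-butyldimethylsilyloxy)-1-[3,4,5-tris(benzyloxy)phenyl]-3-[2,4,6-tris(benzyloxy)phenyl]propyl}phenol | CC(C)(C)[Si](C)(C)O[C@H](Cc1c(OCc9ccccc9)cc(OCc9ccccc9)cc1OCc9ccccc9)[C@@H](c1cc(OCc9ccccc9)c(OCc9ccccc9)c(OCc9ccccc9)c1)c1c(OCc9ccccc9)cc(OCc9ccccc9)cc1O | intermediate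
22 | 4,6-bis(benzyloxy)-2-hydroxy-3-{(1S,2R)-2-(tert-butyldimethylsilyloxy)-1-[3,4,5-tris(benzyloxy)phenyl]-3-[2,4,6-tris(benzyloxy)phenyl]propyl}benzaldehyde | CC(C)(C)[Si](C)(C)O[C@H](Cc1c(OCc9ccccc9)cc(OCc9ccccc9)cc1OCc9ccccc9)[C@@H](c1cc(OCc9ccccc9)c(OCc9ccccc9)c(OCc9ccccc9)c1)c1c(OCc9ccccc9)cc(OCc9ccccc9)c(C=O)c1O | intermediate
23 | 3,5-bis(benzyloxy)-2-(hydroxymethyl)-6-{(1S,2R)-2-(tert-butyldimethylsilyloxy)-1-[3,4,5-tris(benzyloxy)phenyl]-3-[2,4,6-tris(benzyloxy)phenyl]propyl}phenol | CC(C)(C)[Si](C)(C)O[C@H](Cc1c(OCc9ccccc9)cc(OCc9ccccc9)cc1OCc9ccccc9)[C@@H](c1cc(OCc9ccccc9)c(OCc9ccccc9)c(OCc9ccccc9)c1)c1c(OCc9ccccc9)cc(OCc9ccccc9)c(CO)c1O | intermediate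
24 | 3,5-bis(benzyloxy)-2-[(4-methylbenzenesulfonyl)methyl]-6-{(1S,2R)-2-(tert-butyldimethylsilyloxy)-1-[3,4,5-tris(benzyloxy)phenyl]-3-[2,4,6-tris(benzyloxy)phenyl]propyl}phenol | CC(C)(C)[Si](C)(C)O[C@H](Cc1c(OCc9ccccc9)cc(OCc9ccccc9)cc1OCc9ccccc9)[C@@H](c1cc(OCc9ccccc9)c(OCc9ccccc9)c(OCc9ccccc9)c1)c1c(OCc9ccccc9)cc(OCc9ccccc9)c(CS(=O)(=O)c2ccc(C)cc2)c1O | intermediate
25 | (tert-butyldimethylsilyloxy)acetaldehyde | CC(C)(C)[Si](C)(C)OCC=O | starting material
26 | 3,5-bis(benzyloxy)-6-methylidene-2-{(1S,2R)-2-(tert-butyldimethylsilyloxy)-1-[3,4,5-tris(benzyloxy)phenyl]-3-[2,4,6-tris(benzyloxy)phenyl]propyl}cyclohexa-2,4-dien-1-one | CC(C)(C)[Si](C)(C)O[C@H](Cc1c(OCc9ccccc9)cc(OCc9ccccc9)cc1OCc9ccccc9)[C@@H](c1cc(OCc9ccccc9)c(OCc9ccccc9)c(OCc9ccccc9)c1)C1=C(OCc9ccccc9)C=C(OCc9ccccc9)C(=C)C1=O | intermediate (not isolated)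
27 | (3R)-5,7-bis(benzyloxy)-3-(tert-butyldimethylsilyloxy)-8-{(1S,2R)-2-(tert-butyldimethylsilyloxy)-1-[3,4,5-tris(benzyloxy)phenyl]-3-[2,4,6-tris(benzyloxy)phenyl]propyl}-3,4-dihydro-2H-chromen-2-ol (C2 anomers) | CC(C)(C)[Si](C)(C)O[C@H](Cc1c(OCc9ccccc9)cc(OCc9ccccc9)cc1OCc9ccccc9)[C@@H](c1cc(OCc9ccccc9)c(OCc9ccccc9)c(OCc9ccccc9)c1)c1c(OCc9ccccc9)cc(OCc9ccccc9)c2c1OC(O)[C@H](O[Si](C)(C)C(C)(C)C)C2 | intermediate
28 | 5-bromo-1,2,3-trimethoxybenzene | COc1cc(Br)cc(OC)c1OC | starting material
29 | 5-bromobenzene-1,2,3-triol | Oc1cc(Br)cc(O)c1O | intermediate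
30 | 5-bromo-1,2,3-tris(benzyloxy)benzene | Brc1cc(OCc9ccccc9)c(OCc9ccccc9)c(OCc9ccccc9)c1 | intermediate
31 | [3,4,5-tris(benzyloxy)phenyl]magnesium bromide | Br[Mg]c1cc(OCc9ccccc9)c(OCc9ccccc9)c(OCc9ccccc9)c1 | intermediate (not isolated)
32 | (1S,2R)-3-{4,6-bis(benzyloxy)-2-hydroxy-3-[(1S,2R)-2-(tert-butyldimethylsilyloxy)-1-[3,4,5-tris(benzyloxy)phenyl]-3-[2,4,6-tris(benzyloxy)phenyl]propyl]phenyl}-2-(tert-butyldimethylsilyloxy)-1-[3,4,5-tris(benzyloxy)phenyl]propan-1-ol | CC(C)(C)[Si](C)(C)O[C@H](Cc1c(OCc9ccccc9)cc(OCc9ccccc9)cc1OCc9ccccc9)[C@@H](c1cc(OCc9ccccc9)c(OCc9ccccc9)c(OCc9ccccc9)c1)c1c(OCc9ccccc9)cc(OCc9ccccc9)c(C[C@@H](O[Si](C)(C)C(C)(C)C)[C@@H](O)c2cc(OCc9ccccc9)c(OCc9ccccc9)c(OCc9ccccc9)c2)c1O | intermediate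
33 | (2R,3R)-5,7-bis(benzyloxy)-3-(tert-butyldimethylsilyloxy)-8-{(1S,2R)-2-(tert-butyldimethylsilyloxy)-1-[3,4,5-tris(benzyloxy)phenyl]-3-[2,4,6-tris(benzyloxy)phenyl]propyl}-2-[3,4,5-tris(benzyloxy)phenyl]-3,4-dihydro-2H-chromene | CC(C)(C)[Si](C)(C)O[C@H](Cc1c(OCc9ccccc9)cc(OCc9ccccc9)cc1OCc9ccccc9)[C@@H](c1cc(OCc9ccccc9)c(OCc9ccccc9)c(OCc9ccccc9)c1)c1c(OCc9ccccc9)cc(OCc9ccccc9)c2c1O[C@H](c1cc(OCc9ccccc9)c(OCc9ccccc9)c(OCc9ccccc9)c1)[C@H](O[Si](C)(C)C(C)(C)C)C2 | intermediate
34 | (2R,3R)-5,7-bis(benzyloxy)-8-{(1S,2R)-2-hydroxy-1-[3,4,5-tris(benzyloxy)phenyl]-3-[2,4,6-tris(benzyloxy)phenyl]propyl}-2-[3,4,5-tris(benzyloxy)phenyl]-3,4-dihydro-2H-chromen-3-ol | O[C@H](Cc1c(OCc9ccccc9)cc(OCc9ccccc9)cc1OCc9ccccc9)[C@@H](c1cc(OCc9ccccc9)c(OCc9ccccc9)c(OCc9ccccc9)c1)c1c(OCc9ccccc9)cc(OCc9ccccc9)c2c1O[C@H](c1cc(OCc9ccccc9)c(OCc9ccccc9)c(OCc9ccccc9)c1)[C@H](O)C2 | intermediate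
35 | 3,4,5-tris(benzyloxy)benzoic acid | OC(=O)c1cc(OCc9ccccc9)c(OCc9ccccc9)c(OCc9ccccc9)c1 | starting material
36 | 3,4,5-tris(benzyloxy)benzoyl chloride | ClC(=O)c1cc(OCc9ccccc9)c(OCc9ccccc9)c(OCc9ccccc9)c1 | intermediate (not isolated)
37 | (2R,3R)-5,7-bis(benzyloxy)-8-{(1S,2R)-2-[3,4,5-tris(benzyloxy)benzoyloxy]-1-[3,4,5-tris(benzyloxy)phenyl]-3-[2,4,6-tris(benzyloxy)phenyl]propyl}-2-[3,4,5-tris(benzyloxy)phenyl]-3,4-dihydro-2H-chromen-3-yl 3,4,5-tris(benzyloxy)benzoate | O=C(O[C@H](Cc1c(OCc9ccccc9)cc(OCc9ccccc9)cc1OCc9ccccc9)[C@@H](c1cc(OCc9ccccc9)c(OCc9ccccc9)c(OCc9ccccc9)c1)c1c(OCc9ccccc9)cc(OCc9ccccc9)c2c1O[C@H](c1cc(OCc9ccccc9)c(OCc9ccccc9)c(OCc9ccccc9)c1)[C@H](OC(=O)c1cc(OCc9ccccc9)c(OCc9ccccc9)c(OCc9ccccc9)c1)C2)c1cc(OCc9ccccc9)c(OCc9ccccc9)c(OCc9ccccc9)c1 | intermediate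
38 | (2R,3R)-5,7-dihydroxy-8-[(1S,2R)-2-(3,4,5-trihydroxybenzoyloxy)-1-(3,4,5-trihydroxyphenyl)-3-(2,4,6-trihydroxyphenyl)propyl]-2-(3,4,5-trihydroxyphenyl)-3,4-dihydro-2H-chromen-3-yl 3,4,5-trihydroxybenzoate | O=C(O[C@H](Cc1c(O)cc(O)cc1O)[C@@H](c1cc(O)c(O)c(O)c1)c1c(O)cc(O)c2c1O[C@H](c1cc(O)c(O)c(O)c1)[C@H](OC(=O)c1cc(O)c(O)c(O)c1)C2)c1cc(O)c(O)c(O)c1 | target

## Step count and least certain steps

Total step count: 22. Longest linear sequence: 18 steps (1, 2, 4, 5, 6, 7, 9, 10, 11, 12, 13, 14, 15, 18, 19, 20, 21, 22).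

**Step 15 (key step).** The unsubstituted, strongly donor-stabilised quinone methide may be consumed by self-condensation or by re-addition of sulfinate before the enamine adds. The α-silyloxy enamine is less nucleophilic than a simple alkyl enamine, the aldehyde may self-condense under base, and an uncatalysed enol pathway would erode facial selectivity at C3.
Fallback, from sulfone 24 back to lactol 27: the auxiliary-bound glycolate (4S)-4-benzyl-3-[(tert-butyldimethylsilyloxy)acetyl]-1,3-oxazolidin-2-one F1 is made from 3 and (tert-butyldimethylsilyloxy)acetyl chloride. Its sodium enolate (NaN(SiMe3)2, THF, −78 °C, in excess so that one equivalent releases the quinone methide from 24) is alkylated at the methylene on the face opposite the benzyl group, giving the imide (4S)-4-benzyl-3-[(2R)-3-aryl-2-(tert-butyldimethylsilyloxy)propanoyl]-1,3-oxazolidin-2-one F2. Warming with DMAP lets the C8a phenol displace the auxiliary to give the (3R)-3-silyloxychroman-2-one F3, and i-Bu2AlH at −78 °C reduces the lactone to 27.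

**Step 4.** Lithiation may compete at the carbon between the two benzyloxy groups or at a benzylic CH2. The 2,6-dioxygenated aryl group may also transfer slowly from copper, so that 1,2-addition to the imide takes over.
Fallback, from phenol 6 back to imide 10, with ring A as the electrophile and ring B as the nucleophile: formylation of 6 (MgCl2, Et3N, (CH2O)n) gives 2,4-bis(benzyloxy)-6-hydroxybenzaldehyde F4, and MeOCH2Cl with i-Pr2NEt gives 2,4-bis(benzyloxy)-6-(methoxymethoxy)benzaldehyde F5. Knoevenagel–Doebner condensation then gives (2E)-3-[2,4-bis(benzyloxy)-6-(methoxymethoxy)phenyl]prop-2-enoic acid F6, and acylation of (4R)-4-benzyl-1,3-oxazolidin-2-one through the pivalic anhydride gives the (4R)-cinnamoyl imide F7. Copper-catalysed addition of Grignard reagent 31 gives the (4R)-imide of the (3S)-3,3-diarylpropanoic acid F8; the enantiomeric auxiliary is needed because the two aryl groups have exchanged roles. LiOH/H2O2 releases (3S)-3-[2,4-bis(benzyloxy)-6-(methoxymethoxy)phenyl]-3-[3,4,5-tris(benzyloxy)phenyl]propanoic acid F9, and acylation of 3 as in step 2 gives 10.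

**Step 18.** Facial selectivity of the aryl addition may be modest if the magnesium phenoxide engages the aldehyde in a chelate. Enolisation of the α-silyloxy aldehyde by the basic reagent, or silyl migration to the new alkoxide, would erode C3 or scramble the protecting pattern.
Fallback, from lactol 27 back to alcohol 32: oxidation with Ag2CO3 on Celite gives the (3R)-3-silyloxychroman-2-one F3. Opening with MeNH(OMe)·HCl and AlMe3 gives the (2R)-N-methoxy-N-methyl-2-silyloxy-3-arylpropanamide F10. Aryllithium from 30 (n-BuLi, excess) gives the (2R)-2-silyloxy-1-[3,4,5-tris(benzyloxy)phenyl]propan-1-one F11. Reagent-controlled reduction with the (S)-configured B-methyl oxazaborolidine and BH3·SMe2 (Corey–Bakshi–Shibata reduction, aryl as the large group) gives 32.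

**Step 19.** Partial ionisation of the benzylic oxyphosphonium would lose the inversion (2,3-trans flavan) or lead to elimination towards a styrene; the hindered phenol slows the SN2 closure.
Fallback, from lactol 27 back to flavan 33: it makes no new compound beyond those already listed (F0). Ketone F11, reached through F3 and F10 as above, is treated with Et3SiH and BF3·OEt2 in CH2Cl2 at −78 °C. The phenol closes to the cyclic hemiketal, and the 2-aryl oxocarbenium ion should be reduced by hydride delivery anti to the pseudoaxial C3 silyloxy group, giving the 2,3-cis flavan 33 without a benzylic substitution.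

**Step 22.** Hydrogenolysis of seventeen benzyl ethers may stall at partially benzylated stages, the benzylic O1–C2 bond may be over-reduced, and the pyrogallol units may oxidise during isolation.
Fallback, from 37 back to 38, with no new compound (F0): Lewis-acid debenzylation with BCl3 and pentamethylbenzene as cation scavenger in CH2Cl2 at −78 °C, which leaves aryl esters and the ring C ether intact.

## Further compounds

F1 | step 15 | (4S)-4-benzyl-3-[(tert-butyldimethylsilyloxy)acetyl]-1,3-oxazolidin-2-one | O=C1OC[C@H](Cc2ccccc2)N1C(=O)CO[Si](C)(C)C(C)(C)C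
F2 | step 15 | (4S)-4-benzyl-3-[(2R)-3-{4,6-bis(benzyloxy)-2-hydroxy-3-[(1S,2R)-2-(tert-butyldimethylsilyloxy)-1-[3,4,5-tris(benzyloxy)phenyl]-3-[2,4,6-tris(benzyloxy)phenyl]propyl]phenyl}-2-(tert-butyldimethylsilyloxy)propanoyl]-1,3-oxazolidin-2-one | CC(C)(C)[Si](C)(C)O[C@H](Cc1c(OCc9ccccc9)cc(OCc9ccccc9)cc1OCc9ccccc9)[C@@H](c1cc(OCc9ccccc9)c(OCc9ccccc9)c(OCc9ccccc9)c1)c1c(OCc9ccccc9)cc(OCc9ccccc9)c(C[C@@H](O[Si](C)(C)C(C)(C)C)C(=O)N2C(=O)OC[C@@H]2Cc2ccccc2)c1O
F3 | step 15 | (3R)-5,7-bis(benzyloxy)-3-(tert-butyldimethylsilyloxy)-8-{(1S,2R)-2-(tert-butyldimethylsilyloxy)-1-[3,4,5-tris(benzyloxy)phenyl]-3-[2,4,6-tris(benzyloxy)phenyl]propyl}-3,4-dihydro-2H-chromen-2-one | CC(C)(C)[Si](C)(C)O[C@H](Cc1c(OCc9ccccc9)cc(OCc9ccccc9)cc1OCc9ccccc9)[C@@H](c1cc(OCc9ccccc9)c(OCc9ccccc9)c(OCc9ccccc9)c1)c1c(OCc9ccccc9)cc(OCc9ccccc9)c2c1OC(=O)[C@H](O[Si](C)(C)C(C)(C)C)C2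
F4 | step 4 | 2,4-bis(benzyloxy)-6-hydroxybenzaldehyde | O=Cc1c(O)cc(OCc9ccccc9)cc1OCc9ccccc9
F5 | step 4 | 2,4-bis(benzyloxy)-6-(methoxymethoxy)benzaldehyde | O=Cc1c(OCOC)cc(OCc9ccccc9)cc1OCc9ccccc9
F6 | step 4 | (2E)-3-[2,4-bis(benzyloxy)-6-(methoxymethoxy)phenyl]prop-2-enoic acid | OC(=O)/C=C/c1c(OCOC)cc(OCc9ccccc9)cc1OCc9ccccc9
F7 | step 4 | (4R)-4-benzyl-3-{(2E)-3-[2,4-bis(benzyloxy)-6-(methoxymethoxy)phenyl]prop-2-enoyl}-1,3-oxazolidin-2-one | O=C1OC[C@@H](Cc2ccccc2)N1C(=O)/C=C/c1c(OCOC)cc(OCc9ccccc9)cc1OCc9ccccc9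
F8 | step 4 | (4R)-4-benzyl-3-{(3S)-3-[2,4-bis(benzyloxy)-6-(methoxymethoxy)phenyl]-3-[3,4,5-tris(benzyloxy)phenyl]propanoyl}-1,3-oxazolidin-2-one | O=C1OC[C@@H](Cc2ccccc2)N1C(=O)C[C@@H](c1cc(OCc9ccccc9)c(OCc9ccccc9)c(OCc9ccccc9)c1)c1c(OCc9ccccc9)cc(OCc9ccccc9)cc1OCOC
F9 | step 4 | (3S)-3-[2,4-bis(benzyloxy)-6-(methoxymethoxy)phenyl]-3-[3,4,5-tris(benzyloxy)phenyl]propanoic acid | OC(=O)C[C@@H](c1cc(OCc9ccccc9)c(OCc9ccccc9)c(OCc9ccccc9)c1)c1c(OCc9ccccc9)cc(OCc9ccccc9)cc1OCOC
F10 | step 18 | (2R)-3-{4,6-bis(benzyloxy)-2-hydroxy-3-[(1S,2R)-2-(tert-butyldimethylsilyloxy)-1-[3,4,5-tris(benzyloxy)phenyl]-3-[2,4,6-tris(benzyloxy)phenyl]propyl]phenyl}-2-(tert-butyldimethylsilyloxy)-N-methoxy-N-methylpropanamide | CC(C)(C)[Si](C)(C)O[C@H](Cc1c(OCc9ccccc9)cc(OCc9ccccc9)cc1OCc9ccccc9)[C@@H](c1cc(OCc9ccccc9)c(OCc9ccccc9)c(OCc9ccccc9)c1)c1c(OCc9ccccc9)cc(OCc9ccccc9)c(C[C@@H](O[Si](C)(C)C(C)(C)C)C(=O)N(C)OC)c1O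
F11 | step 18 | (2R)-3-{4,6-bis(benzyloxy)-2-hydroxy-3-[(1S,2R)-2-(tert-butyldimethylsilyloxy)-1-[3,4,5-tris(benzyloxy)phenyl]-3-[2,4,6-tris(benzyloxy)phenyl]propyl]phenyl}-2-(tert-butyldimethylsilyloxy)-1-[3,4,5-tris(benzyloxy)phenyl]propan-1-one | CC(C)(C)[Si](C)(C)O[C@H](Cc1c(OCc9ccccc9)cc(OCc9ccccc9)cc1OCc9ccccc9)[C@@H](c1cc(OCc9ccccc9)c(OCc9ccccc9)c(OCc9ccccc9)c1)c1c(OCc9ccccc9)cc(OCc9ccccc9)c(C[C@@H](O[Si](C)(C)C(C)(C)C)C(=O)c2cc(OCc9ccccc9)c(OCc9ccccc9)c(OCc9ccccc9)c2)c1O
F0 | step 19 | none | none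
F0 | step 22 | none | none
A1 | alternative 1 | cyclic dimethylsilyl ether bridging the C7 oxygen and Cβ, silicon trans to the Cγ pyrogallol ring | C[Si]1(C)Oc2cc(OCc9ccccc9)c3C[C@@H](O[Si](C)(C)C(C)(C)C)[C@@H](c4cc(OCc9ccccc9)c(OCc9ccccc9)c(OCc9ccccc9)c4)Oc3c2[C@H](c2cc(OCc9ccccc9)c(OCc9ccccc9)c(OCc9ccccc9)c2)[C@H]1Cc1c(OCc9ccccc9)cc(OCc9ccccc9)cc1OCc9ccccc9
A2 | alternative 2 | ring A phenol from the benzannulation (C8a–OH free, C7 tert-butyl ether, C5 triisopropylsilyl ether) | CC(C)(C)[Si](C)(C)O[C@H](Cc1c(OCc9ccccc9)cc(OCc9ccccc9)cc1OCc9ccccc9)[C@@H](c1cc(OCc9ccccc9)c(OCc9ccccc9)c(OCc9ccccc9)c1)c1c(OC(C)(C)C)cc(O[Si](C(C)C)(C(C)C)C(C)C)c(C[C@@H](O[Si](C)(C)C(C)(C)C)[C@@H](O[Si](CC)(CC)CC)c2cc(OCc9ccccc9)c(OCc9ccccc9)c(OCc9ccccc9)c2)c1O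
A3 | alternative 3 | Cβ pinacol boronate of the full carbon skeleton | CC1(C)OB(OC1(C)C)[C@H](Cc1c(OCc9ccccc9)cc(OCc9ccccc9)cc1OCc9ccccc9)[C@@H](c1cc(OCc9ccccc9)c(OCc9ccccc9)c(OCc9ccccc9)c1)c1c(OCc9ccccc9)cc(OCc9ccccc9)c2c1O[C@H](c1cc(OCc9ccccc9)c(OCc9ccccc9)c(OCc9ccccc9)c1)[C@H](O[Si](C)(C)C(C)(C)C)C2
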